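**Retrosynthetic overview**
Target 35 ⇐ hexabenzyl ether 34 (hydrogenolysis) ⇐ phenol–alcohol 33 by Mitsunobu closure of the lower pyran ring (ring F) at O1–C2 with inversion.
The strategy rests on lower ring D (C4a, C5, C6, C7, C8, C8a), a pentasubstituted phloroglucinol whose oxygens O5, O7 and O1 (on C8a) must be told apart so that upper C4 sits on C6 and not C8. Ring D is therefore built de novo by Danheiser benzannulation of cyclobutenone 16 with siloxyalkyne 26 (lower C4a–C5 and C8–C8a formed), which delivers O5–H, O7–Bn and O(C8a)–Si(iPr)3.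
16 ⇐ ketene [2+2] of cis-flavan-4-ylacetic acid 7 with benzyl ethynyl ether 13; 7 ⇐ Reformatsky addition and ionic reduction (sets C4) on (2S)-flavanone 4 ⇐ asymmetric arylation of chromone 2 (sets C2).
26 ⇐ terminal alkyne 23 (ynolate oxidation, O-silylation) ⇐ acetylide opening of anti epoxy alcohol 19 ⇐ Sharpless kinetic resolution of allylic alcohol 18 ⇐ 4-benzyloxybenzaldehyde 17.
Ring order: A/C from the chromone (ring B added in step 2), cyclobutenone, ring D (step 16), ring F (step 19); ring E comes with the aldehyde.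

Key step: step 16

**Remarks**
- Convention: upper unit = rings A (benzo), C (pyran), B (aryl); lower unit = rings D (benzo), F (pyran), E (aryl); flavan numbering within each unit.
- Assumption: the (R)-t-BuPyOx ligand is taken to give the (2S)-flavanone, by analogy with the (S)-ligand/(R)-product sense of this catalyst system; if the sense is opposite, the antipodal ligand is used.

**Route**

Step 1
Reactants: 1 7-hydroxychromone
Product: 2 7-(benzyloxy)-4H-chromen-4-one
Conditions: BnBr, K2CO3, acetone, reflux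
Reagents that add atoms: benzyl bromide, BrCc1ccccc1
Why: Williamson etherification of the acidic C7 phenol, under which the pyranone ring is inert.

Step 2
Reactants: 2 7-(benzyloxy)chromone; 3 4-(benzyloxy)phenylboronic acid
Product: 4 (2S)-7-(benzyloxy)-2-[4-(benzyloxy)phenyl]chroman-4-one
Conditions: Pd(OCOCF3)2 (5 mol %), (R)-t-BuPyOx (6 mol %), NH4PF6 (30 mol %), H2O (5 equiv), ClCH2CH2Cl, 60 °C
Reagents that add atoms: none
Why: Enantioselective conjugate arylation of the chromone under cationic divalent palladium–pyridine-oxazoline catalysis, in which the aryl–palladium species adds across C2=C3 on the face left open by the tert-butyl group of the ligand and so sets upper C2 (S), while protonolysis of the palladium enolate by water releases the flavanone under non-basic conditions that do not open ring C.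

Step 3
Reactants: 4 (2S)-flavanone
Product: 5 ethyl 2-[(2S)-7-(benzyloxy)-2-[4-(benzyloxy)phenyl]-4-hydroxychroman-4-yl]acetate (both C4 epimers)
Conditions: Zn (Me3SiCl-activated), BrCH2CO2Et, THF, 50 °C; aq NH4Cl
Reagents that add atoms: ethyl bromoacetate, CCOC(=O)CBr
Why: Reformatsky reaction, whose weakly basic zinc ester enolate adds to the C4 ketone instead of deprotonating C3, so that ring C is not opened by retro-oxa-Michael reaction and C2 keeps its configuration, while the configuration of the new C4 carbinol does not matter because C4 is ionised in step 4.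

Step 4
Reactants: 5 β-hydroxy ester
Product: 6 ethyl 2-[(2S,4R)-7-(benzyloxy)-2-[4-(benzyloxy)phenyl]chroman-4-yl]acetate (2,4-cis)
Conditions: Et3SiH, BF3·OEt2, CH2Cl2, −78 → −40 °C
Reagents that add atoms: none
Why: Ionic hydrogenation in which BF3 ionises the tertiary benzylic C4 hydroxyl (the cation is stabilised by O1 and O7) and Et3SiH should deliver hydride pseudo-axially on the face bearing H2, opposite the equatorial C2 aryl group, setting C4 (R) with the acetate arm cis to the aryl group, while the low temperature spares the benzyl ethers and the O1–C2 benzylic ether bond.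

Step 5
Reactants: 6 cis ester
Product: 7 2-[(2S,4R)-7-(benzyloxy)-2-[4-(benzyloxy)phenyl]chroman-4-yl]acetic acid
Conditions: LiOH, THF/MeOH/H2O, rt; then 1 M HCl
Reagents that add atoms: lithium hydroxide, [Li+].[OH-]
Why: Saponification of the ethyl ester, which touches neither stereocentre because C4 is β and not α to the carboxylate.

Step 6
Reactants: 8 trichloroethylene; 9 benzyl alcohol
Product: 10 benzyl (E)-1,2-dichlorovinyl ether
Conditions: KH, THF, 0 °C; then 8, −50 °C → rt
Reagents that add atoms: none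
Why: Base-mediated addition–elimination of the potassium alkoxide on trichloroethylene (through dichloroacetylene), the standard entry to 1,2-dichlorovinyl ethers as alkynyl ether precursors.

Step 7
Reactants: 10 benzyl (E)-1,2-dichlorovinyl ether
Product: 13 benzyl ethynyl ether (used as a cold solution), via benzyl chloroethynyl ether 11 (not isolated), via lithium benzyloxyacetylide 12 (not isolated)
Conditions: n-BuLi (2.2 equiv), Et2O, −78 → −40 °C; H2O, −78 °C; cold pentane extract kept ≤0 °C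
Reagents that add atoms: none
Why: Lithiation at the CHCl terminus with loss of LiCl gives chloroalkyne 11, chlorine–lithium exchange gives acetylide 12 and protonation gives ynol ether 13, which is kept cold and dilute and used at once because benzyl alkynyl ethers rearrange by a [3,3] shift on warming.

Step 8
Reactants: 7 cis-flavan-4-ylacetic acid; 13 benzyl ethynyl ether
Product: 16 3-(benzyloxy)-4-[(2S,4R)-7-(benzyloxy)-2-[4-(benzyloxy)phenyl]chroman-4-yl]cyclobut-2-en-1-one as both epimers at the cyclobutenone sp3 carbon, via acid chloride 14 (not isolated), via alkylketene 15 (not isolated)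
Conditions: (COCl)2, DMF (cat.), CH2Cl2, 0 °C → rt; evaporate; slow addition to 13 (3 equiv), Et3N, CH2Cl2, 0 °C → rt
Reagents that add atoms: none
Why: Dehydrochlorination of 14 by Et3N gives monoalkylketene 15, which is trapped in a ketene–alkoxyalkyne [2+2] cycloaddition in which the nucleophilic unsubstituted alkyne carbon bonds to the ketene carbonyl carbon, so that OBn ends on C3 and the flavanyl group on the sp3 carbon C4 of the cyclobutenone; slow addition into excess 13 suppresses ketene dimerisation, and the new sp3 centre need not be controlled because it becomes aromatic in step 16.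

Step 9
Reactants: 17 4-(benzyloxy)benzaldehyde
Product: 18 rac-1-[4-(benzyloxy)phenyl]prop-2-en-1-ol
Conditions: CH2=CHMgBr, THF, −78 → 0 °C; aq NH4Cl
Reagents that add atoms: vinylmagnesium bromide, C=C[Mg]Br
Why: Grignard 1,2-addition to the aldehyde.

Step 10
Reactants: 18 racemic allylic alcohol
Product: 19 (S)-[4-(benzyloxy)phenyl][(2R)-oxiran-2-yl]methanol
Conditions: Ti(OiPr)4 (0.2 equiv), L-(+)-DIPT (0.24 equiv), t-BuOOH (0.6 equiv), 4 Å MS, CH2Cl2, −20 °C
Reagents that add atoms: tert-butyl hydroperoxide, CC(C)(C)OO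
Why: Sharpless kinetic resolution, in which the titanium tartrate complex epoxidises the (R)-alcohol fast (aryl outranks vinyl, so this is the spatial counterpart of the fast (S)-enantiomer of alkyl vinyl carbinols) and delivers oxygen to give the erythro (anti) epoxy alcohol, setting lower C2 (S) and C3 (R) in flavan numbering; the slow (S)-alcohol is left behind and separated.

Step 11
Reactants: 19 epoxy alcohol
Product: 20 {(S)-[4-(benzyloxy)phenyl][(2R)-oxiran-2-yl]methoxy}(tert-butyl)dimethylsilane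
Conditions: t-BuMe2SiCl, imidazole, DMF, 0 °C → rt
Reagents that add atoms: tert-butyldimethylsilyl chloride, CC(C)(C)[Si](C)(C)Cl
Why: Silylation of the secondary benzylic hydroxyl, which blocks Payne rearrangement and marks this oxygen as the later leaving group.

Step 12
Reactants: 20 silylated epoxide
Product: 21 (1S,2R)-1-[4-(benzyloxy)phenyl]-1-[(tert-butyldimethylsilyl)oxy]-5-(trimethylsilyl)pent-4-yn-2-ol
Conditions: Me3SiC≡CH, n-BuLi, THF, −78 °C; BF3·OEt2; then 20, −78 °C
Reagents that add atoms: (trimethylsilyl)acetylene, C#C[Si](C)(C)C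
Why: BF3-promoted alkynylation of the terminal epoxide, in which the lithium acetylide attacks the unsubstituted CH2 at −78 °C so that lower C3 keeps its configuration and carries the free hydroxyl.

Step 13
Reactants: 21 homopropargylic alcohol
Product: 22 {[(1S,2R)-2-(benzyloxy)-1-[4-(benzyloxy)phenyl]-5-(trimethylsilyl)pent-4-yn-1-yl]oxy}(tert-butyl)dimethylsilane
Conditions: 2-benzyloxy-1-methylpyridinium triflate, MgO, PhCF3, 83 °C
Reagents that add atoms: 2-benzyloxy-1-methylpyridinium triflate, C[n+]1ccccc1OCc1ccccc1.[O-]S(=O)(=O)C(F)(F)F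
Why: Neutral thermal benzyl transfer from the pyridinium salt with MgO as acid scavenger, which avoids the alkoxide that would trigger 1,2-silyl migration between the vicinal oxygens under NaH/BnBr.

Step 14
Reactants: 22 silylalkyne
Product: 23 {[(1S,2R)-2-(benzyloxy)-1-[4-(benzyloxy)phenyl]pent-4-yn-1-yl]oxy}(tert-butyl)dimethylsilane
Conditions: K2CO3 (cat.), MeOH, rt
Reagents that add atoms: none
Why: Methanolysis of the alkynyl C–Si bond, which leaves the silyl ether and benzyl ethers untouched now that no free hydroxyl neighbours the silyl ether.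

Step 15
Reactants: 23 terminal alkyne
Product: 26 {[(4R,5S)-4-(benzyloxy)-5-[4-(benzyloxy)phenyl]-5-[(tert-butyldimethylsilyl)oxy]pent-1-yn-1-yl]oxy}tri(propan-2-yl)silane, via lithium acetylide 24 (not isolated), via lithium ynolate 25 (not isolated)
Conditions: LiN(SiMe3)2, THF, −78 °C; t-BuOOLi (from t-BuOOH + LiN(SiMe3)2), −78 → 0 °C; iPr3SiOTf, −78 °C
Reagents that add atoms: tert-butyl hydroperoxide, CC(C)(C)OO; triisopropylsilyl triflate, CC(C)[Si](OS(=O)(=O)C(F)(F)F)(C(C)C)C(C)C
Why: Oxidation of the lithium acetylide by lithium tert-butyl peroxide gives the lithium ynolate, and the bulky silyl triflate traps it on oxygen, the established preparation of triisopropylsiloxyalkynes from terminal alkynes.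

Step 16
Reactants: 16 3-benzyloxy-4-(flavan-4-yl)cyclobutenone; 26 siloxyalkyne
Product: 31 ring D phenol (O5 free; O7 benzyl; O on C8a triisopropylsilyl) 3-(benzyloxy)-2-[(2S,4S)-7-(benzyloxy)-2-[4-(benzyloxy)phenyl]chroman-4-yl]-6-[(2R,3S)-2-(benzyloxy)-3-[4-(benzyloxy)phenyl]-3-[(tert-butyldimethylsilyl)oxy]propyl]-5-[(triisopropylsilyl)oxy]phenol, via vinylketene 27 (not isolated), via vinylcyclobutenone 28 (not isolated), via dienylketene 29 (not isolated), via cyclohexadienone 30 (not isolated)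
Conditions: 16 (1.0 equiv), 26 (1.2 equiv), degassed PhMe, 80 °C, then 110 °C
Reagents that add atoms: none
Why: Heating opens 16 by 4π electrocyclic ring opening to vinylketene 27, whose C=C=O unit takes up the electron-rich siloxyalkyne in a regioselective [2+2] cycloaddition to give 2-vinylcyclobutenone 28; a second 4π opening gives dienylketene 29, which closes by 6π electrocyclisation to cyclohexadienone 30 and tautomerises to phenol 31. The closest known reaction type is the Danheiser benzannulation of cyclobutenones with siloxyalkynes to resorcinol monosilyl ethers; the 3-alkoxy group and the secondary alkyl group at C4 of the cyclobutenone extend that precedent to a pattern not yet tried. Ring D is closed in the 6π electrocyclisation (C5–C6) after the [2+2]/ring-opening sequence has made C4a–C5 and C8–C8a; the ring ends aromatic, so no stereocentre is created and the configuration of the cyclobutenone sp3 carbon is erased. The selectivity needed is the orientation of the ketene–alkyne union: the nucleophilic alkyne carbon bearing the side chain bonds to the electrophilic ketene carbonyl carbon, which puts the chain on C4a between the new C5 hydroxyl and the silyloxy group on C8a, with OBn on C7 and the upper unit on C6. The di-ortho-substituted phenol should resist acylation by remaining ketene, and the slight excess of 26 keeps the vinylketene concentration low.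

Step 17
Reactants: 31 ring D phenol
Product: 32 O5-benzyl ether of 31, i.e. 1,5-bis(benzyloxy)-6-[(2S,4S)-flavan-4-yl]-2-[(2R,3S)-side chain]-3-[(triisopropylsilyl)oxy]benzene with all other groups as in 31
Conditions: NaH, BnBr, Bu4NI (cat.), DMF, 0 °C → rt
Reagents that add atoms: benzyl bromide, BrCc1ccccc1
Why: Williamson benzylation of the only free hydroxyl, which ensures that only the oxygen on C8a can later close ring F and so fixes the C4–C6 linkage.

Step 18
Reactants: 32 fully protected ring D compound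
Product: 33 phenol–alcohol (1S,2R)-2-(benzyloxy)-1-[4-(benzyloxy)phenyl]-3-{2,4-bis(benzyloxy)-3-[(2S,4S)-7-(benzyloxy)-2-[4-(benzyloxy)phenyl]chroman-4-yl]-6-hydroxyphenyl}propan-1-ol
Conditions: Bu4NF, AcOH (1:1), THF, rt → 40 °C
Reagents that add atoms: none
Why: Fluoride cleaves the aryl triisopropylsilyl ether and the secondary tert-butyldimethylsilyl ether together, with acetic acid buffering the phenoxide and alkoxide.

Step 19
Reactants: 33 phenol–alcohol
Product: 34 (2R,3R)-3,5,7-tris(benzyloxy)-6-[(2S,4S)-7-(benzyloxy)-2-[4-(benzyloxy)phenyl]chroman-4-yl]-2-[4-(benzyloxy)phenyl]chromane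
Conditions: PPh3, DIAD, PhMe (0.01 M), 0 °C → rt
Reagents that add atoms: none
Why: Intramolecular Mitsunobu etherification, in which the benzylic C2 hydroxyl is activated as its oxyphosphonium ion and displaced by the C8a phenoxide (6-exo-tet) with inversion, turning C2 from S to R and giving the 2,3-cis ring F, with the non-polar solvent and low temperature chosen to disfavour ionisation.

Step 20
Reactants: 34 hexabenzyl ether
Product: 35 (2R,3R)-6-[(2S,4S)-7-hydroxy-2-(4-hydroxyphenyl)chroman-4-yl]-2-(4-hydroxyphenyl)chromane-3,5,7-triol (target)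
Conditions: H2 (1 atm), Pd(OH)2/C, THF/MeOH, rt
Reagents that add atoms: none
Why: Hydrogenolysis of the five aryl and one alkyl benzyl ethers, conditions under which the flavan C2–O bonds and the C4–C6 link of benzylated flavan dimers are known to survive.

**Compound list**
1 | 7-hydroxy-4H-chromen-4-one | O=c1ccoc2cc(O)ccc12 | starting material
2 | 7-(benzyloxy)-4H-chromen-4-one | O=c1ccoc2cc(OCc3ccccc3)ccc12 | intermediate
3 | 4-(benzyloxy)phenylboronic acid | OB(O)c1ccc(OCc2ccccc2)cc1 | starting material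
4 | (2S)-7-(benzyloxy)-2-[4-(benzyloxy)phenyl]chroman-4-one | O=C1C[C@@H](c2ccc(OCc3ccccc3)cc2)Oc2cc(OCc3ccccc3)ccc12 | intermediate
5 | ethyl 2-[(2S)-7-(benzyloxy)-2-[4-(benzyloxy)phenyl]-4-hydroxychroman-4-yl]acetate (C4 epimers) | CCOC(=O)CC1(O)C[C@@H](c2ccc(OCc3ccccc3)cc2)Oc2cc(OCc3ccccc3)ccc12 | intermediate
6 | ethyl 2-[(2S,4R)-7-(benzyloxy)-2-[4-(benzyloxy)phenyl]chroman-4-yl]acetate | CCOC(=O)C[C@H]1C[C@@H](c2ccc(OCc3ccccc3)cc2)Oc2cc(OCc3ccccc3)ccc12 | intermediate
7 | 2-[(2S,4R)-7-(benzyloxy)-2-[4-(benzyloxy)phenyl]chroman-4-yl]acetic acid | OC(=O)C[C@H]1C[C@@H](c2ccc(OCc3ccccc3)cc2)Oc2cc(OCc3ccccc3)ccc12 | intermediate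
8 | trichloroethylene | ClC=C(Cl)Cl | starting material
9 | benzyl alcohol | OCc1ccccc1 | starting material
10 | benzyl (E)-1,2-dichlorovinyl ether | Cl/C=C(/Cl)OCc1ccccc1 | intermediate
11 | benzyl chloroethynyl ether | ClC#COCc1ccccc1 | intermediate
12 | lithium (benzyloxy)acetylide | [Li]C#COCc1ccccc1 | intermediate
13 | benzyl ethynyl ether | C#COCc1ccccc1 | intermediate
14 | 2-[(2S,4R)-7-(benzyloxy)-2-[4-(benzyloxy)phenyl]chroman-4-yl]acetyl chloride | ClC(=O)C[C@H]1C[C@@H](c2ccc(OCc3ccccc3)cc2)Oc2cc(OCc3ccccc3)ccc12 | intermediate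
15 | [(2S,4R)-7-(benzyloxy)-2-[4-(benzyloxy)phenyl]chroman-4-yl]ketene | O=C=C[C@H]1C[C@@H](c2ccc(OCc3ccccc3)cc2)Oc2cc(OCc3ccccc3)ccc12 | intermediate
16 | 3-(benzyloxy)-4-[(2S,4R)-7-(benzyloxy)-2-[4-(benzyloxy)phenyl]chroman-4-yl]cyclobut-2-en-1-one (epimers at the cyclobutenone sp3 carbon) | O=C1C=C(OCc2ccccc2)C1[C@H]4C[C@@H](c2ccc(OCc3ccccc3)cc2)Oc2cc(OCc3ccccc3)ccc24 | intermediate
17 | 4-(benzyloxy)benzaldehyde | O=Cc1ccc(OCc2ccccc2)cc1 | starting material
18 | rac-1-[4-(benzyloxy)phenyl]prop-2-en-1-ol | C=CC(O)c1ccc(OCc2ccccc2)cc1 | intermediate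
19 | (S)-[4-(benzyloxy)phenyl][(2R)-oxiran-2-yl]methanol | O[C@@H](c1ccc(OCc2ccccc2)cc1)[C@H]1CO1 | intermediate
20 | {(S)-[4-(benzyloxy)phenyl][(2R)-oxiran-2-yl]methoxy}(tert-butyl)dimethylsilane | CC(C)(C)[Si](C)(C)O[C@@H](c1ccc(OCc2ccccc2)cc1)[C@H]1CO1 | intermediate
21 | (1S,2R)-1-[4-(benzyloxy)phenyl]-1-[(tert-butyldimethylsilyl)oxy]-5-(trimethylsilyl)pent-4-yn-2-ol | C[Si](C)(C)C#CC[C@@H](O)[C@@H](O[Si](C)(C)C(C)(C)C)c1ccc(OCc2ccccc2)cc1 | intermediate
22 | {[(1S,2R)-2-(benzyloxy)-1-[4-(benzyloxy)phenyl]-5-(trimethylsilyl)pent-4-yn-1-yl]oxy}(tert-butyl)dimethylsilane | C[Si](C)(C)C#CC[C@@H](OCc1ccccc1)[C@@H](O[Si](C)(C)C(C)(C)C)c1ccc(OCc2ccccc2)cc1 | intermediate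
23 | {[(1S,2R)-2-(benzyloxy)-1-[4-(benzyloxy)phenyl]pent-4-yn-1-yl]oxy}(tert-butyl)dimethylsilane | C#CC[C@@H](OCc1ccccc1)[C@@H](O[Si](C)(C)C(C)(C)C)c1ccc(OCc2ccccc2)cc1 | intermediate
24 | lithium acetylide of 23 | [Li]C#CC[C@@H](OCc1ccccc1)[C@@H](O[Si](C)(C)C(C)(C)C)c1ccc(OCc2ccccc2)cc1 | intermediate
25 | lithium (4R,5S)-4-(benzyloxy)-5-[4-(benzyloxy)phenyl]-5-[(tert-butyldimethylsilyl)oxy]pent-1-yn-1-olate | [Li]OC#CC[C@@H](OCc1ccccc1)[C@@H](O[Si](C)(C)C(C)(C)C)c1ccc(OCc2ccccc2)cc1 | intermediate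
26 | {[(4R,5S)-4-(benzyloxy)-5-[4-(benzyloxy)phenyl]-5-[(tert-butyldimethylsilyl)oxy]pent-1-yn-1-yl]oxy}tri(propan-2-yl)silane | CC(C)[Si](C(C)C)(C(C)C)OC#CC[C@@H](OCc1ccccc1)[C@@H](O[Si](C)(C)C(C)(C)C)c1ccc(OCc2ccccc2)cc1 | intermediate
27 | vinylketene from 16: 3-(benzyloxy)-4-(flavan-4-yl)buta-1,3-dien-1-one, flavanyl trans to the ketenyl carbon | O=C=C/C(OCc1ccccc1)=C/[C@H]4C[C@@H](c2ccc(OCc3ccccc3)cc2)Oc2cc(OCc3ccccc3)ccc24 | intermediate
28 | [2+2] adduct: 2-(side chain)-3-(triisopropylsilyloxy)-4-[1-(benzyloxy)-2-(flavan-4-yl)vinyl]cyclobut-2-en-1-one | O=C1C(C[C@@H](OCc2ccccc2)[C@@H](O[Si](C)(C)C(C)(C)C)c2ccc(OCc3ccccc3)cc2)=C(O[Si](C(C)C)(C(C)C)C(C)C)C1/C(OCc2ccccc2)=C/[C@H]4C[C@@H](c2ccc(OCc3ccccc3)cc2)Oc2cc(OCc3ccccc3)ccc24 | intermediate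
29 | dienylketene: 2-(side chain)-3-(triisopropylsilyloxy)-5-(benzyloxy)-6-(flavan-4-yl)hexa-1,3,5-trien-1-one, drawn in the geometry that cyclises | O=C=C(C[C@@H](OCc1ccccc1)[C@@H](O[Si](C)(C)C(C)(C)C)c1ccc(OCc2ccccc2)cc1)/C(O[Si](C(C)C)(C(C)C)C(C)C)=C\C(OCc1ccccc1)=C\[C@H]4C[C@@H](c2ccc(OCc3ccccc3)cc2)Oc2cc(OCc3ccccc3)ccc24 | intermediate
30 | cyclohexa-2,4-dienone tautomer of 31 | O=C1C(C[C@@H](OCc2ccccc2)[C@@H](O[Si](C)(C)C(C)(C)C)c2ccc(OCc3ccccc3)cc2)=C(O[Si](C(C)C)(C(C)C)C(C)C)C=C(OCc2ccccc2)C1[C@H]4C[C@@H](c2ccc(OCc3ccccc3)cc2)Oc2cc(OCc3ccccc3)ccc24 | intermediate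
31 | 3-(benzyloxy)-2-[(2S,4S)-7-(benzyloxy)-2-[4-(benzyloxy)phenyl]chroman-4-yl]-6-[(2R,3S)-2-(benzyloxy)-3-[4-(benzyloxy)phenyl]-3-[(tert-butyldimethylsilyl)oxy]propyl]-5-[(triisopropylsilyl)oxy]phenol | Oc1c(C[C@@H](OCc2ccccc2)[C@@H](O[Si](C)(C)C(C)(C)C)c2ccc(OCc3ccccc3)cc2)c(O[Si](C(C)C)(C(C)C)C(C)C)cc(OCc2ccccc2)c1[C@H]4C[C@@H](c2ccc(OCc3ccccc3)cc2)Oc2cc(OCc3ccccc3)ccc24 | intermediate
32 | O5-benzyl ether of 31 | c5ccccc5COc1c(C[C@@H](OCc2ccccc2)[C@@H](O[Si](C)(C)C(C)(C)C)c2ccc(OCc3ccccc3)cc2)c(O[Si](C(C)C)(C(C)C)C(C)C)cc(OCc2ccccc2)c1[C@H]4C[C@@H](c2ccc(OCc3ccccc3)cc2)Oc2cc(OCc3ccccc3)ccc24 | intermediate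
33 | (1S,2R)-2-(benzyloxy)-1-[4-(benzyloxy)phenyl]-3-{2,4-bis(benzyloxy)-3-[(2S,4S)-7-(benzyloxy)-2-[4-(benzyloxy)phenyl]chroman-4-yl]-6-hydroxyphenyl}propan-1-ol | c5ccccc5COc1c(C[C@@H](OCc2ccccc2)[C@@H](O)c2ccc(OCc3ccccc3)cc2)c(O)cc(OCc2ccccc2)c1[C@H]4C[C@@H](c2ccc(OCc3ccccc3)cc2)Oc2cc(OCc3ccccc3)ccc24 | intermediate
34 | (2R,3R)-3,5,7-tris(benzyloxy)-6-[(2S,4S)-7-(benzyloxy)-2-[4-(benzyloxy)phenyl]chroman-4-yl]-2-[4-(benzyloxy)phenyl]chromane | c5ccccc5COc1c6C[C@@H](OCc2ccccc2)[C@@H](c2ccc(OCc3ccccc3)cc2)Oc6cc(OCc2ccccc2)c1[C@H]4C[C@@H](c2ccc(OCc3ccccc3)cc2)Oc2cc(OCc3ccccc3)ccc24 | intermediate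
35 | (2R,3R)-6-[(2S,4S)-7-hydroxy-2-(4-hydroxyphenyl)chroman-4-yl]-2-(4-hydroxyphenyl)chromane-3,5,7-triol | Oc1ccc([C@@H]2C[C@H](c3c(O)cc4c(c3O)C[C@@H](O)[C@@H](c3ccc(O)cc3)O4)c3ccc(O)cc3O2)cc1 | target

**Count**
Total: 20 steps. Longest linear sequence: 12 steps (steps 9–20, from 17 to 35).

**Steps most likely to fail**

1. Step 16 (benzannulation). The 3-benzyloxy group stabilises the cyclobutenone as a vinylogous ester, so ring opening may need temperatures at which the vinylketene dimerises or the siloxyalkyne degrades. The bulky flavanyl group next to the ketene may also slow the [2+2] union.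

2. Step 19 (Mitsunobu closure). The oxyphosphonium ion sits on a 4-benzyloxybenzylic carbon and may ionise, so that displacement loses its stereospecificity and the 2,3-trans ring forms alongside the cis one. The fallback sets out from 33 and returns at 34, and closes the same O1–C2 bond with retention after correcting C2. The phenol is converted into the aryl triflate F1 (PhNTf2, Et3N, CH2Cl2). The benzylic alcohol is oxidised to the aryl ketone F2 (Dess–Martin periodinane, NaHCO3, CH2Cl2). Felkin–Anh reduction (K[s-Bu3BH], THF, −78 °C), with the α-benzyloxy group anti to the incoming hydride, should give the syn (1R,2R) alcohol F3. Palladium-catalysed intramolecular aryl etherification (Pd(OAc)2, 2-(di-tert-butylphosphino)-1,1'-binaphthyl, Cs2CO3, PhMe, 80 °C) then forms O1–C8a with retention at C2 and gives 34.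

3. Step 4 (ionic hydrogenation). Hydride delivery to the planar C4 cation may show poor facial selectivity, and the Lewis acid may also cleave the O1–C2 benzylic ether bond. The fallback sets out from 5 and returns at 6. Dehydration with the Burgess reagent (PhMe, 50 °C) gives the flav-3-ene ester F4 (the exocyclic isomer would converge). Hydrogenation (H2, Pd/C, EtOAc/EtOH) adds hydrogen syn from the face opposite the C2 aryl group to give the 2,4-cis flavan and removes both benzyl groups, giving the diphenol ester F5. Re-benzylation (BnBr, K2CO3, DMF) returns 6.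

**Further compounds**
F1 | step 19 | aryl triflate of 33 (triflate on the C8a oxygen; (1S,2R) alcohol unchanged) | c5ccccc5COc1c(C[C@@H](OCc2ccccc2)[C@@H](O)c2ccc(OCc3ccccc3)cc2)c(OS(=O)(=O)C(F)(F)F)cc(OCc2ccccc2)c1[C@H]4C[C@@H](c2ccc(OCc3ccccc3)cc2)Oc2cc(OCc3ccccc3)ccc24
F2 | step 19 | (2R)-2-(benzyloxy)-1-[4-(benzyloxy)phenyl]propan-1-one bearing the ring D aryl triflate on C3 | c5ccccc5COc1c(C[C@@H](OCc2ccccc2)C(=O)c2ccc(OCc3ccccc3)cc2)c(OS(=O)(=O)C(F)(F)F)cc(OCc2ccccc2)c1[C@H]4C[C@@H](c2ccc(OCc3ccccc3)cc2)Oc2cc(OCc3ccccc3)ccc24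
F3 | step 19 | (1R,2R) syn alcohol, the C1 epimer of F1 | c5ccccc5COc1c(C[C@@H](OCc2ccccc2)[C@H](O)c2ccc(OCc3ccccc3)cc2)c(OS(=O)(=O)C(F)(F)F)cc(OCc2ccccc2)c1[C@H]4C[C@@H](c2ccc(OCc3ccccc3)cc2)Oc2cc(OCc3ccccc3)ccc24
F4 | step 4 | ethyl 2-[(2S)-7-(benzyloxy)-2-[4-(benzyloxy)phenyl]-2H-chromen-4-yl]acetate | CCOC(=O)CC1=C[C@@H](c2ccc(OCc3ccccc3)cc2)Oc2cc(OCc3ccccc3)ccc12
F5 | step 4 | ethyl 2-[(2S,4R)-7-hydroxy-2-(4-hydroxyphenyl)chroman-4-yl]acetate | CCOC(=O)C[C@H]1C[C@@H](c2ccc(O)cc2)Oc2cc(O)ccc12
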